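## Retrosynthetic overview

1. The target comes from acetylation and reductive desulfonylation of a 14-membered sulfone; the macrocycle is closed last, at C2–C3, by a decarboxylative alkenylation that also sets C2.
2. The seco acid comes from C13–C14 sulfone alkylation of a dihydrofuran sulfone acid with an (S,S)-epoxy allylic chloride that carries the vinyl iodide (Shi epoxidation; chain from (E)-geranylacetone).
3. The sulfone acid comes from palladium opening of an allylic lactone, itself from a one-pot directed carboxylation/Birch reduction of symmetric 3,4-bis(hydroxymethyl)furan (from diethyl furan-3,4-dicarboxylate).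
4. Ring order: dihydrofuran (by dearomatisation), then the oxirane (on the open chain), then the 14-membered carbocycle.

Assumption: macrocycle positions use cembrane numbering (C1 = ring alkene carbon bearing C14; C2 = O-bearing stereocentre; C16 = ring OCH2; C17 = CH2O on C15), in which the target is 2S,7S,8S; (E)-geranylacetone, diethyl furan-3,4-dicarboxylate and both antipodes of the Shi ketone are taken as purchasable.

## Route

Step 1
Reactants: 1 diethyl furan-3,4-dicarboxylate
Product: 2 furan-3,4-diyldimethanol
Conditions: LiAlH4 (2.2 equiv), THF, 0 °C → rt; Fieser work-up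
Reagents that add atoms: none
Why: Exhaustive hydride reduction of both ester groups (ester-to-alcohol reduction) leaves the furan intact and creates no stereocentre.

Step 2
Reactants: 2 furan-3,4-diyldimethanol
Product: 5 (±)-3,4-bis(hydroxymethyl)-2,5-dihydrofuran-2-carboxylic acid, via trilithium furoate 3 (not isolated), via tetralithium enediolate 4 (not isolated)
Conditions: n-BuLi (3.1 equiv), TMEDA, THF, −78 → 0 °C; CO2, −78 °C; Ar purge; NH3(l), Li (2.5 equiv), −78 °C; NH4Cl; aq HCl to pH 3, 0 °C
Reagents that add atoms: carbon dioxide, O=C=O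
Why: Proposed new method: the lithium alkoxides direct n-BuLi to an adjacent α-position (alkoxide-directed ortho-lithiation, known for 3-furylmethanol), CO2 traps the furyl-lithium, and the resulting 2-furoate is the only reducible π-system for lithium in ammonia, which protonates C5 and then, on NH4Cl quench of the enediolate, C2 (Birch reduction of a 3-substituted 2-furoic acid is the closest known reaction), so one pot breaks both the symmetry and the aromaticity and fixes which α-carbon will carry the alkenyl group, the racemic C2 centre being erased in step 10.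

Step 3
Reactants: 5 (±)-3,4-bis(hydroxymethyl)-2,5-dihydrofuran-2-carboxylic acid
Product: 7 (±)-4-(hydroxymethyl)-3-[(phenylsulfonyl)methyl]-2,5-dihydrofuran-2-carboxylic acid, via bicyclic allylic lactone 6 (not isolated)
Conditions: EDC·HCl (1.05 equiv), CH2Cl2/DMF (0.01 M), 0 °C; then Pd(PPh3)4 (5 mol%), PhSO2Na (1.5 equiv), THF, rt; aq HCl
Reagents that add atoms: sodium benzenesulfinate, [Na+].[O-]S(=O)c1ccccc1
Why: Only the hydroxymethyl group next to the carboxyl can lactonise (carbodiimide lactonisation; the other arm is barred by Bredt strain), and this strained allylic lactone ionises with zerovalent palladium to a π-allyl carboxylate that sulfinate attacks at the unhindered CH2 terminus (Tsuji–Trost allylic sulfonylation), which differentiates the two arms without protecting groups.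

Step 4
Reactants: 8 (E)-geranylacetone
Product: 10 (E)-6,10-dimethylundeca-5,9-dien-1-yne, via enol phosphate 9 (not isolated)
Conditions: LiN(i-Pr)2 (1.05 equiv), THF, −78 °C; ClP(O)(OEt)2, −78 °C → rt; LiN(i-Pr)2 (2.3 equiv), −78 °C → rt; H2O
Reagents that add atoms: none
Why: Kinetic enolisation toward the methyl group, O-phosphorylation and base-induced elimination of the enol phosphate give the terminal alkyne without touching the E-alkene (Negishi methyl ketone-to-alkyne conversion).

Step 5
Reactants: 10 (E)-6,10-dimethylundeca-5,9-dien-1-yne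
Product: 12 (1E,5E)-1-iodo-2,6,10-trimethylundeca-1,5,9-triene, via alkenylalane 11 (not isolated)
Conditions: Me3Al (2 equiv), Cp2ZrCl2 (0.25 equiv), CH2Cl2, rt; I2, THF, −30 °C
Reagents that add atoms: trimethylaluminium, C[Al](C)C; iodine, II
Why: Zirconium-catalysed syn-methylalumination of the terminal alkyne (Negishi carboalumination) puts methyl on the internal carbon and aluminium on the terminus, and iodinolysis with retention gives the E-trisubstituted vinyl iodide.

Step 6
Reactants: 12 (1E,5E)-1-iodo-2,6,10-trimethylundeca-1,5,9-triene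
Product: 13 (2E,6E,10E)-11-iodo-2,6,10-trimethylundeca-2,6,10-trien-1-ol
Conditions: SeO2 (0.1 equiv), t-BuOOH (3 equiv), salicylic acid (0.1 equiv), CH2Cl2, 0 °C → rt, stopped at about 60% conversion
Reagents that add atoms: selenium dioxide (catalytic oxygen carrier), O=[Se]=O; tert-butyl hydroperoxide, CC(C)(C)OO
Why: SeO2-catalysed allylic oxidation (ene reaction then [2,3]-sigmatropic shift) attacks the E-methyl of the terminal, most accessible trisubstituted alkene, while the iodoalkene is electronically deactivated.

Step 7
Reactants: 13 (2E,6E,10E)-11-iodo-2,6,10-trimethylundeca-2,6,10-trien-1-ol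
Product: 14 (2E,6E,10E)-1-chloro-11-iodo-2,6,10-trimethylundeca-2,6,10-triene
Conditions: NCS, Me2S, CH2Cl2, −40 → 0 °C
Reagents that add atoms: N-chlorosuccinimide, O=C1CCC(=O)N1Cl
Why: Corey–Kim chlorination converts the primary allylic alcohol into the chloride by SN2 displacement of an alkoxysulfonium ion, with no allylic transposition or change of alkene geometry.

Step 8
Reactants: 14 (2E,6E,10E)-1-chloro-11-iodo-2,6,10-trimethylundeca-2,6,10-triene
Product: 15 (2S,3S)-2-[(3E)-5-chloro-4-methylpent-3-en-1-yl]-3-[(3E)-4-iodo-3-methylbut-3-en-1-yl]-2-methyloxirane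
Conditions: ent-Shi ketone (L-fructose-derived, 0.3 equiv), Oxone (2KHSO5·KHSO4·K2SO4), K2CO3, Bu4NHSO4, MeCN/DMM–aq buffer (pH 10.5), −10 → 0 °C
Reagents that add atoms: potassium peroxymonosulfate (active salt of Oxone), [K+].[O-]S(=O)(=O)OO
Why: Shi asymmetric epoxidation reacts only at the central electron-rich alkene, because the allylic chloride and the iodine deactivate the other two, and the spiro transition state of the ent-ketone (the D-fructose ketone gives R,R epoxides) delivers oxygen to the face that gives the (S,S)-epoxide.

Step 9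
Reactants: 7 (±)-4-(hydroxymethyl)-3-[(phenylsulfonyl)methyl]-2,5-dihydrofuran-2-carboxylic acid; 15 (2S,3S)-epoxy chloride
Product: 17 seco acid (epimers at ring C2 and at the sulfonyl carbon), via trilithium sulfonyl carbanion 16 (not isolated)
Conditions: LiN(SiMe3)2 (3.1 equiv), THF/DMPU, −78 °C; then 15, −78 → −20 °C; aq NH4Cl, citric acid
Reagents that add atoms: none
Why: The α-sulfonyl allyl carbanion alkylates the primary allylic chloride at its α-carbon by SN2 (Biellmann-type sulfone coupling), which joins C14 to C13 with retention of the E-alkene, while the new sulfone-bearing centre is uncontrolled and is removed in step 11.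

Step 10
Reactants: 17 seco acid
Product: 18 (2S,7S,8S)-7,8-epoxy-14-(phenylsulfonyl)-2,16-epoxycembra-1(15),3E,11E-trien-17-ol (both C14 epimers)
Conditions: Ir[dF(CF3)ppy]2(dtbbpy)PF6 (2 mol%), NiCl2(dme) (10 mol%), chiral cyano-bis(oxazoline) ligand (12 mol%; the antipode that gives 2S is picked by screening), Cs2CO3 (1.5 equiv), DMF (0.002 M), blue LEDs, rt
Reagents that add atoms: none
Why: Proposed new method: the excited iridium photocatalyst oxidises the caesium carboxylate, loss of CO2 gives a planar α-oxy allylic radical at C2 (so both C2 epimers converge), zerovalent nickel inserts into the vinyl iodide of the same molecule with retention, the radical is captured at its less hindered C2 terminus to give a trivalent alkyl(alkenyl)nickel species, and reductive elimination, whose face is set by the chiral ligand, forms C2–C3, the 14-membered ring and the 2S centre; the closest known reactions are the metallaphotoredox decarboxylative alkenylation of α-oxy acids with vinyl iodides and the enantioconvergent nickel-catalysed decarboxylative arylation of α-amino acids.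

Step 11
Reactants: 18 macrocyclic sulfone
Product: 19 (2S,7S,8S)-7,8:2,16-diepoxycembra-1(15),3E,11E-trien-17-ol
Conditions: PdCl2(dppp) (10 mol%), LiBHEt3 (3.5 equiv), THF, −20 → 0 °C, short reaction time; aq NH4Cl
Reagents that add atoms: none
Why: Palladium-catalysed reductive desulfonylation (ionisation of the allylic sulfone to a π-allyl complex and hydride transfer to the less substituted terminus C14) removes the sulfone and its stereocentre while keeping the tetrasubstituted ring alkene in place, and the hindered trisubstituted epoxide is expected to survive the short exposure at low temperature.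

Step 12
Reactants: 19 17-hydroxy macrocycle
Product: 20 CNP0140293.1
Conditions: Ac2O, pyridine, DMAP (cat.), CH2Cl2, 0 °C
Reagents that add atoms: acetic anhydride, CC(=O)OC(C)=O
Why: DMAP-catalysed acylation of the only hydroxyl group (nucleophilic catalysis) gives the acetate without affecting the epoxide or the stereocentres.

## Compound list

1 | diethyl furan-3,4-dicarboxylate | CCOC(=O)c1cocc1C(=O)OCC | starting material
2 | furan-3,4-diyldimethanol | OCc1cocc1CO | intermediate
3 | trilithium 3,4-bis(oxidomethyl)furan-2-carboxylate | [Li+].[Li+].[Li+].[O-]Cc1coc(C([O-])=O)c1C[O-] | intermediate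
4 | tetralithium enediolate from Birch reduction of 3 (exocyclic C(OLi)2 at C2, 3,4-bis(lithiooxymethyl), 2,5-dihydrofuran ring) | [Li+].[Li+].[Li+].[Li+].[O-]CC1=C(C[O-])C(=C([O-])[O-])OC1 | intermediate
5 | (±)-3,4-bis(hydroxymethyl)-2,5-dihydrofuran-2-carboxylic acid | OC(=O)C1OCC(CO)=C1CO | intermediate
6 | (±)-4-(hydroxymethyl)-2,7-dioxabicyclo[3.3.0]oct-4-en-8-one | O=C1OCC2=C(CO)COC12 | intermediate
7 | (±)-4-(hydroxymethyl)-3-[(phenylsulfonyl)methyl]-2,5-dihydrofuran-2-carboxylic acid | OC(=O)C1OCC(CO)=C1CS(=O)(=O)c1ccccc1 | intermediate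
8 | (E)-geranylacetone, (5E)-6,10-dimethylundeca-5,9-dien-2-one | CC(=O)CC/C=C(\C)CCC=C(C)C | starting material
9 | diethyl (5E)-6,10-dimethylundeca-1,5,9-trien-2-yl phosphate | C=C(CC/C=C(\C)CCC=C(C)C)OP(=O)(OCC)OCC | intermediate
10 | (E)-6,10-dimethylundeca-5,9-dien-1-yne | C#CCC/C=C(\C)CCC=C(C)C | intermediate
11 | dimethyl[(1E,5E)-2,6,10-trimethylundeca-1,5,9-trien-1-yl]alane | C[Al](C)/C=C(\C)CC/C=C(\C)CCC=C(C)C | intermediate
12 | (1E,5E)-1-iodo-2,6,10-trimethylundeca-1,5,9-triene | I/C=C(\C)CC/C=C(\C)CCC=C(C)C | intermediate
13 | (2E,6E,10E)-11-iodo-2,6,10-trimethylundeca-2,6,10-trien-1-ol | OC/C(C)=C/CC/C(C)=C/CC/C(C)=C/I | intermediate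
14 | (2E,6E,10E)-1-chloro-11-iodo-2,6,10-trimethylundeca-2,6,10-triene | ClC/C(C)=C/CC/C(C)=C/CC/C(C)=C/I | intermediate
15 | (2S,3S)-2-[(3E)-5-chloro-4-methylpent-3-en-1-yl]-3-[(3E)-4-iodo-3-methylbut-3-en-1-yl]-2-methyloxirane | ClC/C(C)=C/CC[C@]1(C)O[C@H]1CC/C(C)=C/I | intermediate
16 | trilithium salt of 7 (carboxylate, alkoxide and α-sulfonyl carbanion) | [Li+].[Li+].[Li+].[O-]CC1=C([CH-]S(=O)(=O)c2ccccc2)C(C([O-])=O)OC1 | intermediate
17 | 4-(hydroxymethyl)-3-{(3E)-6-[(2S,3S)-3-((3E)-4-iodo-3-methylbut-3-en-1-yl)-2-methyloxiran-2-yl]-3-methyl-1-(phenylsulfonyl)hex-3-en-1-yl}-2,5-dihydrofuran-2-carboxylic acid, epimers at ring C2 and at the sulfonyl carbon | OC(=O)C1OCC(CO)=C1C(S(=O)(=O)c1ccccc1)C/C(C)=C/CC[C@]2(C)O[C@H]2CC/C(C)=C/I | intermediate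
18 | (2S,7S,8S)-7,8-epoxy-14-(phenylsulfonyl)-2,16-epoxycembra-1(15),3E,11E-trien-17-ol, both C14 epimers (target skeleton with OH for OAc and PhSO2 on C14) | OCC1=C2C(S(=O)(=O)c4ccccc4)C/C(C)=C/CC[C@]3(C)O[C@H]3CC/C(C)=C/[C@@H]2OC1 | intermediate
19 | (2S,7S,8S)-7,8:2,16-diepoxycembra-1(15),3E,11E-trien-17-ol | OCC1=C2CC/C(C)=C/CC[C@]3(C)O[C@H]3CC/C(C)=C/[C@@H]2OC1 | intermediate
20 | CNP0140293.1, (2S,7S,8S)-17-acetoxy-7,8:2,16-diepoxycembra-1(15),3E,11E-triene | CC(=O)OCC1=C2CC/C(C)=C/CC[C@]3(C)O[C@H]3CC/C(C)=C/[C@@H]2OC1 | target

## Step count and risks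

Total step count: 12. Longest linear sequence: 9 steps (8 → 20, steps 4–12).

**Step 10 (ring closure with control of C2).** This is the most likely step to fail, through dilution effects or poor control at C2 next to the sulfonyl centre. The fallback separates the two events; it sets out from 13 (with 7) and returns at 18. Compound 13 is acetylated to the iodotrienyl acetate F1, epoxidised under the step 8 conditions to the epoxy acetate F2, and methanolysed (K2CO3, MeOH) to the epoxy alcohol F3. The same iridium/nickel system then couples 7 with F3 intermolecularly, where the ligand only has to discriminate the faces of the planar C2 radical, giving the open-chain sulfonyl diol F4. The ring is then closed at C13–C14 instead, by Mitsunobu-type C-alkylation of the allylic sulfone with the primary allylic alcohol (Bu3P=CHCN, toluene, 100 °C, high dilution; the other hydroxymethyl group cannot cyclise onto C14), which gives 18.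

**Step 2 (one-pot carboxylation and Birch reduction).** The trilithium salt may be too insoluble, or the reduction may not be clean. The fallback sets out from 2 and returns at 5. The lithiation/CO2 stage is worked up with acid to isolate the aromatic lactone 3-(hydroxymethyl)-4H-furo[3,4-b]furan-6-one F5. F5 is saponified with NaOH and the sodium furoate is reduced with sodium amalgam in buffered water at 0 °C. This classical aqueous electron-transfer reduction of 2-furoates needs neither ammonia nor the lithium trianion, and acidification gives 5.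

**Step 3 (strained lactone and palladium sulfonylation).** The lactone may not form, or may oligomerise. The fallback sets out from 5 and returns at 7, and differentiates the arms enzymatically. Peracetylation (Ac2O, pyridine; aqueous work-up frees the acid) gives the diacetate acid F6. Immobilised Candida antarctica lipase B in phosphate buffer hydrolyses the less hindered acetate, remote from the carboxyl-bearing carbon, to the monoacetate F7. Pd(PPh3)4 and PhSO2Na then displace the remaining allylic acetate (the free allylic alcohol does not ionise) and give 7.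

## Further compounds

F1 | step 10 | (2E,6E,10E)-11-iodo-2,6,10-trimethylundeca-2,6,10-trien-1-yl acetate | CC(=O)OC/C(C)=C/CC/C(C)=C/CC/C(C)=C/I
F2 | step 10 | (2E)-5-[(2S,3S)-3-((3E)-4-iodo-3-methylbut-3-en-1-yl)-2-methyloxiran-2-yl]-2-methylpent-2-en-1-yl acetate | CC(=O)OC/C(C)=C/CC[C@]1(C)O[C@H]1CC/C(C)=C/I
F3 | step 10 | (2E)-5-[(2S,3S)-3-((3E)-4-iodo-3-methylbut-3-en-1-yl)-2-methyloxiran-2-yl]-2-methylpent-2-en-1-ol | OC/C(C)=C/CC[C@]1(C)O[C@H]1CC/C(C)=C/I
F4 | step 10 | open-chain (2S)-2-alkenyl-4-(hydroxymethyl)-3-[(phenylsulfonyl)methyl]-2,5-dihydrofuran carrying the (7S,8S)-epoxide and the C13 allylic alcohol | OC/C(C)=C/CC[C@]3(C)O[C@H]3CC/C(C)=C/[C@@H]2OCC(CO)=C2CS(=O)(=O)c1ccccc1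
F5 | step 2 | 3-(hydroxymethyl)-4H-furo[3,4-b]furan-6-one | OCc1coc2C(=O)OCc12
F6 | step 3 | (±)-3,4-bis(acetoxymethyl)-2,5-dihydrofuran-2-carboxylic acid | OC(=O)C1OCC(COC(C)=O)=C1COC(C)=O
F7 | step 3 | (±)-3-(acetoxymethyl)-4-(hydroxymethyl)-2,5-dihydrofuran-2-carboxylic acid | OC(=O)C1OCC(CO)=C1COC(C)=O
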